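In a one-step world each mirror-image substrate disappears at its own constant times [reagent][free catalyst] times its own concentration, so however the feed and the catalyst vary in time, the two logarithms of the fractions left keep one ratio. That ratio, ln(left-handed substrate left) over ln(right-handed substrate left), is the selectivity factor, and one is its zero, the symmetric case with no excess. Pooled over the four cedar readings, I read 1.88.

| setting | cedar | flask |
|---|---|---|
| left-handed substrate | 1 M | 1.0 M |
| right-handed substrate | 1 M | 1.0 M |
| reagent | 2 M (fed, over 2.5 d) | 2.00 M (fed, over 2.5 d) |
| free catalyst | 85 mM | 85 mM |
| racemization catalyst | 2 mM | 2.0 mM |
| added ligand | 8.9 mM | 8.9 mM |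
| remark | the very flask that is asked about, followed so far; the fed solution adds 0.50 times the starting volume | the fed solution adds 0.50 times the starting volume |
| time |  | 10 d |

- cedar (time / d: left-handed product / %, right-handed product / %): 1.25: 13.0, 7.0; 2.50: 25.2, 17.0; 4.00: 34.4, 23.8; 5.00: 40.0, 27.4

(each reading ± 1 percentage point)

* left-handed product and right-handed product together, in percent of the left-handed substrate and right-handed substrate charged together, at 10 d
* excess of left-handed product over right-handed product in the product at 10 d
* whether the exchange between left-handed substrate and right-handed substrate keeps pace with the reaction: how far the product's excess at 10 d gets from its value without exchange to its value with instant exchange (above 80% keeps pace, below 20% hardly takes part, else lags behind)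

- free catalyst is single-handed; left-handed substrate and right-handed substrate are mirror images of each other, charged as a racemate, each of them at the stated concentration
- amounts are per litre of the starting volume; all of the dose is in the solution fed
- the analysis behind the earlier runs scatters by 1 percentage point, standard deviation
- an excess is the difference of the two amounts in percent of their sum
- an excess is below zero if the other one leads

This flask is the cedar run carried on, so its charges need no second reading. What must I know well? Exchange first: instant exchange holds the excess at the factor less one over the factor plus one, 30.6%, but the cedar excess has sunk to 18.7% at 5.00 d, well below that, so I reckon without exchange. Next the factor: if I suppose 25.0% of the right-handed substrate left, the left-handed fraction is that raised to the factor, 7.36%, and the excess 10.5%. The last cedar reading alone gives 2.03 and 11.2%. Reach matters more: 33.3% left gives 13.4%, a larger shift.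

So reach is the number to watch. Reagent and substrates are charged equally, 2.00 M against 2.00 M, so after the feed I let the reciprocal of the unreacted share climb straight, which gives 82.6%; I commit to that and to 10.5%.

The forecast says 87% (80% to 93%), higher than mine, and 11% (7% to 17%), and that exchange hardly takes part, since “a plain kinetic resolution with s ≈ 1.9 and no exchange fits the runs”.

The flask gives 81.1% and 11.4%, and there exchange hardly takes part, at 0.26% of the way. The forecast's total stands 5.9 percentage points too high, with 19% of the reagent charge still present in the flask at 10.0 d.

    reagent + free catalyst + left-handed substrate → free catalyst + left-handed product (k = 1.40 × 10⁻⁴ M⁻² s⁻¹)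
    reagent + free catalyst + right-handed substrate → free catalyst + right-handed product (k = 7.60 × 10⁻⁵ M⁻² s⁻¹)
    left-handed substrate + racemization catalyst ⇌ right-handed substrate + racemization catalyst, rate k3*[racemization catalyst]*[left-handed substrate] forward; the back reaction follows from the equilibrium constant (k = 0.00380 M⁻¹ s⁻¹)
    racemization catalyst + added ligand ⇌ idle complex, settled at all times (K = 1.90 × 10⁵ M⁻¹)
    free catalyst ⇌ dormant form (K = 0.320, k = 7.80 × 10⁻⁶ s⁻¹)

The flask's right-handed rest of 28%, raised to the factor, gives 9.13% against the simulated 9.7% of left-handed substrate. The neighbour charged with 0.14 M of free catalyst reaches 87.2%, further. Its right-handed rest of 20%, raised to the factor, gives 4.97% of the left-handed charge and an excess of 8.77%, and that neighbour's simulated excess is 8.67%.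

Readings and results were computed from invented constants; the scatter is artificial.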